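**Retrosynthetic overview**
1. The single disconnection is at the alkyl C–O bond (acyl-O–CH2) of the ester. It leads back to heneicosanoic acid 1 and styrene 2, both purchased.
2. In the forward direction, a catalytic base converts part of 1 into carboxylate ion pair 3. This adds through oxygen to the terminal carbon of ruthenium-bound 2 (anti-Markovnikov hydroacyloxylation) and gives target 4 in one step.
3. No ring is formed. The benzene ring arrives intact in 2 and the C21 chain arrives intact in 1.

Assumption: the SMILES has no stereocentre and no stereogenic double bond, so there is no enantiomer to control; "phenylethyl" is read as 2-phenylethyl as drawn; 1 is taken as a catalogue odd-chain fatty acid sold in gram lots and 2 as a commodity monomer.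

**Route**

Step 1
Reactants: 1 heneicosanoic acid; 2 styrene
Product: 4 phenethyl heneicosanoate, via ammonium heneicosanoate 3 (not isolated)
Conditions: Ru(cod)(2-methylallyl)2 (5 mol %), Ph2P(CH2)5PPh2 (6 mol %), CF3SO3H (10 mol %), iPr2NEt (25 mol %), 2 (4 equiv), 1,4-dioxane (0.5 M in 1), N2, 100 °C, 24–36 h
Reagents that add atoms: none
Why: Proposed new method: anti-Markovnikov hydroacyloxylation of a vinylarene through η6-arene activation. The three catalyst components give an 18-electron cation of divalent ruthenium, [Ru(κ3-P,C,P-(Ph2PCH2CH2)2CH)(η6-styrene)]OTf, in which the metal draws electron density out of the ring so that the vinyl group acts as a Michael-type acceptor. Carboxylate 3, whose nucleophilicity in an aprotic solvent is comparable to that of a secondary amine, attacks the terminal CH2 because only that mode places the charge on the metal-stabilised benzylic carbon. Free acid 1 then protonates that carbon and regenerates 3, and excess 2 displaces the η6-bound ester at 100 °C to close the cycle. iPr2NEt buffers all CF3SO3H, which shuts off the proton-catalysed Markovnikov path, and the estimated reaction enthalpy (about −11 kcal/mol) is similar to that of amine additions that go to high conversion at this temperature. Closest known reaction type: ruthenium-catalysed anti-Markovnikov hydroamination of vinylarenes with secondary amines via η6-arene complexes (same precatalyst mixture), together with stoichiometric nucleophilic addition to the vinyl group of η6-styrene metal complexes. As far as is known, a carboxylic acid nucleophile and C–O bond formation have not been shown in this manifold. The step is a pure addition (C21H42O2 + C8H8 = C29H50O2) and creates no stereocentre.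

Practical notes
- **Order of addition:** premix Ru(cod)(2-methylallyl)2, the diphosphine and CF3SO3H in dioxane for 10 min at 23 °C under N2. Then add iPr2NEt, 1 and 2.
- **Solvent choice:** do not use arene solvents such as toluene or benzene, because they compete for the η6 site.
- **Polymerisation:** at about 2 M styrene, thermal polymerisation over 24 h amounts to only a few percent.
- **Work-up:** evaporate dioxane and excess 2, then filter through a short pad of basic Al2O3 (hexane/EtOAc 30:1). The pad retains residual 1, ammonium salts and ruthenium. Recrystallise from acetone at 0 °C.
- **Regiochemistry check (expected 1H NMR of 4):** δ 4.29 (t, 2H, OCH2), 2.93 (t, 2H, CH2Ph), 2.28 (t, 2H), 1.58 (m, 2H), 1.25 (34H), 0.88 (t, 3H), 7.2–7.3 (5H). A quartet near δ 5.9 would indicate the branched isomer.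

**Compound list**
1 | heneicosanoic acid | CCCCCCCCCCCCCCCCCCCCC(=O)O | starting material
2 | styrene | C=Cc1ccccc1 | starting material
3 | ethyldiisopropylammonium heneicosanoate (ion pair, formed in the flask) | CCCCCCCCCCCCCCCCCCCCC(=O)[O-].CC[NH+](C(C)C)C(C)C | intermediate
4 | 2-phenylethyl heneicosanoate (phenethyl heneicosanoate, achiral) | CCCCCCCCCCCCCCCCCCCCC(=O)OCCc1ccccc1 | target

**Totals**
Total step count: 1
Longest linear sequence: 1 step

**Steps most likely to fail**
The route has only one step, so the list has one entry.

Step 1 (the proposed new step) may fail for three reasons:
- (a) Once the arene has left, carboxylate can chelate ruthenium and hold it as a neutral κ2-carboxylate complex, so turnover may stop.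
- (b) Carboxylate is a much better leaving group than an amine. The bound product can therefore revert by benzylic deprotonation and β-elimination, and conversion may level off early.
- (c) Any unbuffered CF3SO3H would give the branched 1-phenylethyl ester and styrene oligomers.

The fallback is a Fischer esterification, which is known chemistry. It makes the acyl C–O bond instead of the alkyl C–O bond, and the partner is an alcohol rather than an alkene. It sets out from 1 and comes back to the route at 4. Acid 1 is condensed directly with purchased 2-phenylethanol (OCCc1ccccc1, 1.2 equiv) using p-toluenesulfonic acid monohydrate (5 mol %) in toluene at reflux with a Dean–Stark trap for 4–6 h. The mixture is washed with aqueous NaHCO3, dried over Na2SO4 and the product recrystallised from acetone. The step count stays at one, and the fallback makes no compound that is missing from the compound list (entry F0).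

**Further compounds**
F0 | step 1 | none | none
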